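It is easy to take the 10 h on a recipe for 10 h of reaction, and in the south-west flask, fed cold, that is a trap.

| flask | starting material | partner | second reagent | capture agent | temperature | remark | time |
|---|---|---|---|---|---|---|---|
| gamma | 0.020 M | 0.060 M | 0.060 M | 0.40 mM | 20 °C | run made earlier |  |
| epsilon | 0.013 M | 0.060 M | 0.060 M | 0.40 mM | 31 °C | run made earlier |  |
| delta | 0.030 M | 0.060 M | 0.060 M | 0.40 mM | 20 °C | run made earlier |  |
| north-west | 0.020 M (fed, over 8.0 h) | 0.0600 M | 0.0600 M | 0.400 mM | 25 °C | all else is in the flask from the start; the feed brings no volume worth counting | 10 h |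
| south-east | 0.020 M | 0.0600 M | 0.0600 M (fed, over 8.0 h) | 0.400 mM | 25 °C | all else is in the flask from the start; the feed brings no volume worth counting | 10 h |
| west | 0.020 M | 0.0600 M | 0.0600 M | 0.400 mM | 25 °C | everything together at the start | 10 h |
| south-west | 0.020 M (fed, over 8.0 h) | 0.0600 M | 0.0600 M | 0.400 mM |  | the addition at −5 °C, then warmed to 25 °C; the feed brings no volume worth counting | 10 h |

| run | time / h | target / % | starting material / % |
|---|---|---|---|
| gamma | 0.500 | 2.8 | 80.6 |
| gamma | 0.833 | 6.4 | 70.0 |
| gamma | 1.33 | 9.9 | 57.5 |
| gamma | 2.00 | 14.4 | 44.1 |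
| gamma | 4.00 | 22.0 | 20.9 |
| gamma | 6.00 | 25.5 | 9.7 |
| epsilon | 1.00 | 14.4 | 32.6 |
| epsilon | 1.50 | 20.1 | 18.8 |
| epsilon | 2.50 | 23.3 | 7.5 |
| epsilon | 4.00 | 25.3 | 1.1 |
| epsilon | 8.00 | 25.9 | 0 |
| epsilon | 12.0 | 25.4 | 0.2 |
| delta | 2.00 | 13.6 | 45.3 |
| delta | 4.00 | 19.8 | 22.2 |
| delta | 6.00 | 23.8 | 11.1 |
| delta | 8.00 | 24.7 | 6.0 |
| delta | 10.0 | 25.8 | 3.2 |
| delta | 12.0 | 26.1 | 0.3 |

(readings scatter by 0.5 percentage points)

- a species is counted by the starting material in it: one side product B counts as two
- candidate steps: starting material + partner -> open intermediate; second reagent + open intermediate <-> target; starting material + second reagent -> side product A; starting material + target -> side product B; open intermediate + capture agent -> trapped intermediate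

- the flask with the highest amount of target, in percent of the starting material charged ("all alike" if they lie within 1.5 percentage points) (north-west / south-east / west / south-west / all alike)
- final target, as a percentage of the starting material charged, in north-west
- final target, as a percentage of the starting material charged, in south-east
- final target, as a percentage of the starting material charged, in west
- final target, as a percentage of the starting material charged, in south-west

I start from the fraction of the charge left. In gamma, 9.7% of the starting material stands at 6.00 h, so it falls at 0.389 h⁻¹. In epsilon, 18.8% at 1.50 h gives 1.11 h⁻¹. Delta, with a larger charge, reads 0.376 h⁻¹, close to gamma, so I treat the fall as pseudo-first-order. A straight line of the logarithm against temperature gives 0.627 h⁻¹ at 25 °C and 0.0355 h⁻¹ at −5 °C. The first is the loss constant I carry on: the rate at which the starting material falls at 25 °C, as a fraction of what remains.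

Now the ladder of times. The warm half-life, 1.10 h, is shorter than the warm stretch of 2.00 h. That stretch is shorter than the feed of 8.0 h, and the cold half-life, 19.5 h, is longer than the feed. So I expect the south-west flask to store its feed and react late.

I go round twice. If I let nothing react cold, my reckoning keeps 28.5% in the south-west flask at 10 h. Putting the cold loss back, my reckoning ends the feed with 87.0% of the charge unreacted, so I estimate that 24.8% remains. Taking the target per starting material consumed from epsilon's reading of 25.9% at 8.00 h, I estimate 19.5% target in south-west.

The forecast names south-east as the flask with most target, with 25% north-west, 57% south-east, 27% west and 19.5% south-west, and it judges that “side product B and reversal look minor”.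

The flask with most target is south-east, with 24.3% north-west, 45.7% south-east, 26.5% west and 20.6% south-west.

    starting material + partner → open intermediate (k = 9.60 × 10⁻⁴ M⁻¹ s⁻¹, Ea = 56.0 kJ mol⁻¹)
    second reagent + open intermediate ⇌ target (K = 800 M⁻¹, k = 0.0200 M⁻¹ s⁻¹, Ea = 45.0 kJ mol⁻¹, ΔH = −53.0 kJ mol⁻¹)
    starting material + second reagent → side product A (k = 0.00220 M⁻¹ s⁻¹, Ea = 73.0 kJ mol⁻¹)
    starting material + target → side product B (k = 0.00290 M⁻¹ s⁻¹, Ea = 56.0 kJ mol⁻¹)
    open intermediate + capture agent → trapped intermediate (k = 0.00350 M⁻¹ s⁻¹, Ea = 57.0 kJ mol⁻¹)
    (constants at 25 °C)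

South-east stands 11 percentage points below the forecast, and at 10.0 h that flask holds 20.5% side product B, against 8.21% in west. In south-west, 25% of the starting material is left at 10.0 h, beside my 24.8%.

For the south-west flask read at 15 h, the loss constant 0.627 h⁻¹ leaves 1.08%. At that time the computed south-west flask holds 1.40% starting material and 27.4% target.

(The earlier runs and the new flask are calculated with made-up constants; the scatter is artificial.)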